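**Retrosynthetic overview**

1. Numbering: the only ring is the 14-membered carbocycle C1–C14 (C1 = stereocentre; C3=C4 with CH2OH on C4; C7=C8 with CH3 on C8; C11=C12 with CH3 on C12); the side chain on C1 is C1'–C5'. The ring is formed once, in the penultimate step; the last step only reduces a C4 ester to CH2OH.
2. Ring closure: C8–C9, C8–CH3 and the E geometry of C7=C8 are made in one flask from an acyclic precursor that ends in C7H=C8Br2 and in a C9=C10–C11=C12 diene: 9-BBN hydroboration at C9, ring-closing B-alkyl Suzuki–Miyaura coupling at the C–Br bond trans to C6, then methylation of the remaining C–Br bond.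
3. Enabling feature: C8 is a ring sp2 carbon that carries CH3 while its alkene partner C7 carries only H, so the alkene can be held as a 1,1-dibromoalkene whose two C–Br bonds differ only by lying cis or trans to C6; C9 is homoallylic to the Z alkene C11=C12, so it can be unmasked as a primary borane from a diene terminus.
4. Acyclic precursor: Z-selective Still–Gennari olefination (C3=C4) of a C1-stereogenic aldehyde with a dibromoalkenyl phosphonate; C1 and the E alkene C1'=C2' arise together from a Johnson–Claisen rearrangement of an R allylic alcohol (chirality transfer).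
5. That alcohol comes from Ir-catalysed asymmetric allylation and cross-metathesis after allylic oxidation of homoneryl chloride, whose Z alkene C11=C12 is set by nickel-catalysed ring-opening coupling of 5-methyl-2,3-dihydrofuran.

Key step: step 13

Remark: in step 4 (R)-BINAP is assumed to be the ligand antipode that gives the R carbinol (the sense that gives (R)-1-phenylbut-3-en-1-ol from benzyl alcohol); if the sense is the reverse, (S)-BINAP is used.

**Route**

Step 1
Reactants: 1 5-bromo-2-methylpent-2-ene; 2 5-methyl-2,3-dihydrofuran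
Product: 4 (3Z)-4,8-dimethylnona-3,7-dien-1-ol (homonerol), via Grignard reagent 3 (not isolated)
Conditions: Mg, Et2O, reflux; then 2, NiCl2(dppp) (5 mol%), PhMe, 80 °C; then H2O
Reagents that add atoms: none
Why: Nickel-catalysed Kumada-type coupling of a cyclic enol ether, in which zerovalent nickel inserts into the vinylic C–O bond and the alkyl group takes the place of oxygen with retention, so the cis ring relationship becomes the Z alkene C11=C12 and the ring oxygen ends as the C9 hydroxyl.

Step 2
Reactants: 4 homonerol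
Product: 5 (6Z)-9-chloro-2,6-dimethylnona-2,6-diene
Conditions: PPh3, CCl4, CH2Cl2, 40 °C
Reagents that add atoms: tetrachloromethane ClC(Cl)(Cl)Cl
Why: Appel reaction, in which the alkoxyphosphonium ion is displaced by chloride (SN2) under neutral conditions that leave both trisubstituted alkenes alone, giving a chloride that survives the next three steps and later serves as the leaving group for diene formation.

Step 3
Reactants: 5 (6Z)-9-chloro-2,6-dimethylnona-2,6-diene
Product: 6 (2E,6Z)-9-chloro-2,6-dimethylnona-2,6-dien-1-ol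
Conditions: SeO2 (0.3 equiv), t-BuOOH (3 equiv), salicylic acid (0.1 equiv), CH2Cl2, 0 °C to rt
Reagents that add atoms: selenium dioxide O=[Se]=O (oxygen carrier, catalytic), tert-butyl hydroperoxide CC(C)(C)OO (stoichiometric oxygen source)
Why: Riley-type allylic oxidation run catalytically (ene reaction, then 2,3-sigmatropic shift) should hydroxylate the E methyl group of the terminal isopropylidene unit, the least hindered trisubstituted alkene, and so give the E allylic alcohol.

Step 4
Reactants: 6 (2E,6Z)-9-chloro-2,6-dimethylnona-2,6-dien-1-ol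
Product: 8 (4R,5E,9Z)-12-chloro-5,9-dimethyldodeca-1,5,9-trien-4-ol, via enal 7 (not isolated)
Conditions: allyl acetate (10 equiv), [Ir(cod)Cl]2 (2.5 mol%), (R)-BINAP (5 mol%), 3-nitrobenzoic acid (10 mol%), Cs2CO3 (20 mol%), THF, 100 °C
Reagents that add atoms: allyl acetate CC(=O)OCC=C
Why: Krische allylation, in which the iridium catalyst dehydrogenates 6 to enal 7 and uses the hydrogen to form an allyl-iridium species from allyl acetate that adds to the aldehyde through a closed chair transition state, the chiral bisphosphine selecting the face that gives the R carbinol at C2'.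

Step 5
Reactants: 8 (4R,5E,9Z)-12-chloro-5,9-dimethyldodeca-1,5,9-trien-4-ol
Product: 9 (5R,6E,10Z)-13-chloro-2,6,10-trimethyltrideca-2,6,10-trien-5-ol
Conditions: 2-methylbut-2-ene (excess), second-generation Grubbs catalyst RuCl2(=CHPh)(PCy3)(H2IMes) (5 mol%), CH2Cl2, 40 °C
Reagents that add atoms: 2-methylbut-2-ene CC=C(C)C
Why: Olefin cross-metathesis with 2-methylbut-2-ene should exchange only the monosubstituted alkene for the isopropylidene terminus C4'=C5', since the two trisubstituted alkenes do not turn over at 40 °C, and the carbinol centre is not involved.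

Step 6
Reactants: 9 (5R,6E,10Z)-13-chloro-2,6,10-trimethyltrideca-2,6,10-trien-5-ol
Product: 11 (5R,6E,10Z)-2,6,10-trimethyltrideca-2,6,10,12-tetraen-5-ol, via alkyl iodide 10 (not isolated)
Conditions: NaI (3 equiv), DBU (5 equiv), DME, 85 °C
Reagents that add atoms: none
Why: Finkelstein exchange to iodide 10 followed by E2 elimination with the amidine base takes the allylic C10 hydrogen and gives the conjugated diene terminus C9=C10 without generating an alkoxide (which could start an anionic oxy-Cope rearrangement of this 1,5-dien-3-ol) and without touching the Z alkene.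

Step 7
Reactants: 11 (5R,6E,10Z)-2,6,10-trimethyltrideca-2,6,10,12-tetraen-5-ol
Product: 13 ethyl (3R,4E)-4,8-dimethyl-3-[(3Z)-3-methylhexa-3,5-dien-1-yl]nona-4,7-dienoate, via ketene acetal 12 (not isolated)
Conditions: MeC(OEt)3 (8 equiv), EtCO2H (0.1 equiv), 140 °C, EtOH distilled off
Reagents that add atoms: triethyl orthoacetate CC(OCC)(OCC)OCC
Why: Johnson–Claisen rearrangement, in which ketene acetal 12 rearranges through a chair transition state with the C3' chain equatorial, giving the E alkene C1'=C2' and transferring the R carbinol configuration suprafacially across the E allyl unit to the new C1–C2 bond, so that C1 is formed as R.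

Step 8
Reactants: 13 ethyl (3R,4E)-4,8-dimethyl-3-[(3Z)-3-methylhexa-3,5-dien-1-yl]nona-4,7-dienoate
Product: 14 (3R,4E)-4,8-dimethyl-3-[(3Z)-3-methylhexa-3,5-dien-1-yl]nona-4,7-dienal
Conditions: i-Bu2AlH (1.1 equiv), CH2Cl2, −78 °C; MeOH, then aq. potassium sodium tartrate KNaC4H4O6
Reagents that add atoms: none
Why: Partial reduction of the ester with one equivalent of i-Bu2AlH at −78 °C and a cold quench is the standard route to the aldehyde oxidation level, and C1 (β to the carbonyl) cannot epimerise.

Step 9
Reactants: 15 methyl 2-[bis(2,2,2-trifluoroethoxy)phosphoryl]acetate; 16 2-(2-bromoethyl)-1,3-dioxolane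
Product: 18 methyl 2-[bis(2,2,2-trifluoroethoxy)phosphoryl]-4-(1,3-dioxolan-2-yl)butanoate, via sodium phosphonate 17 (not isolated)
Conditions: NaH (1.0 equiv), DMF, 0 °C; then 16, NaI (0.1 equiv), 60 °C
Reagents that add atoms: none
Why: SN2 C-alkylation of the stabilised phosphonoacetate carbanion 17 by the primary bromide is the usual entry to α-substituted Still–Gennari reagents, and the hindered monoalkylated product should alkylate a second time only slowly.

Step 10
Reactants: 18 methyl 2-[bis(2,2,2-trifluoroethoxy)phosphoryl]-4-(1,3-dioxolan-2-yl)butanoate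
Product: 19 methyl 2-[bis(2,2,2-trifluoroethoxy)phosphoryl]-5-oxopentanoate
Conditions: 1 M aq. HCl, THF, rt
Reagents that add atoms: water O
Why: Acid-catalysed acetal hydrolysis frees the aldehyde, while the methyl ester and the trifluoroethyl phosphonate tolerate dilute acid at room temperature.

Step 11
Reactants: 19 methyl 2-[bis(2,2,2-trifluoroethoxy)phosphoryl]-5-oxopentanoate
Product: 20 methyl 2-[bis(2,2,2-trifluoroethoxy)phosphoryl]-6,6-dibromohex-5-enoate
Conditions: CBr4 (2 equiv), PPh3 (2 equiv), Zn dust (2 equiv), CH2Cl2, rt; then 19, 0 °C to rt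
Reagents that add atoms: tetrabromomethane BrC(Br)(Br)Br
Why: Ramirez dibromo-olefination (the first stage of the Corey–Fuchs sequence), in which the weakly basic ylide Ph3P=CBr2 undergoes a Wittig reaction with the aldehyde and should not deprotonate the phosphonoacetate, installs C8 as a CBr2 terminus without any stereochemical question.

Step 12
Reactants: 14 (3R,4E)-4,8-dimethyl-3-[(3Z)-3-methylhexa-3,5-dien-1-yl]nona-4,7-dienal; 20 methyl 2-[bis(2,2,2-trifluoroethoxy)phosphoryl]-6,6-dibromohex-5-enoate
Product: 22 methyl (2Z,5R,6E)-2-(4,4-dibromobut-3-en-1-yl)-6,10-dimethyl-5-[(3Z)-3-methylhexa-3,5-dien-1-yl]undeca-2,6,9-trienoate, via potassium phosphonate 21 (not isolated)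
Conditions: 20, KN(SiMe3)2 (0.98 equiv), 18-crown-6 (5 equiv), THF, −78 °C; then 14, −78 °C
Reagents that add atoms: none
Why: Still–Gennari variant of the Horner–Wadsworth–Emmons reaction, in which the electron-poor trifluoroethyl phosphonate and a crown-ether-separated potassium ion make the addition irreversible and the elimination fast, so the kinetic pathway places the ester cis to C2 and gives the Z enoate at C3=C4.

Step 13
Reactants: 22 methyl (2Z,5R,6E)-2-(4,4-dibromobut-3-en-1-yl)-6,10-dimethyl-5-[(3Z)-3-methylhexa-3,5-dien-1-yl]undeca-2,6,9-trienoate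
Product: 25 methyl (1Z,4R,7Z,11E)-7,11-dimethyl-4-[(2E)-6-methylhepta-2,5-dien-2-yl]cyclotetradeca-1,7,11-triene-1-carboxylate, via alkylborane 23 (not isolated), via macrocyclic bromoalkene 24 (not isolated)
Conditions: 9-BBN-H (1.3 equiv), THF, 0 °C to rt; then added over 10 h to Pd(dppf)Cl2 (10 mol%), AsPh3 (20 mol%), Cs2CO3 (3 equiv), DMF/THF/H2O, 45 °C, final 2 mM; then MeB(OH)2 (5 equiv), Pd(OAc)2 (10 mol%), SPhos (20 mol%), 70 °C
Reagents that add atoms: methylboronic acid CB(O)O
Why: Proposed new method: 9-BBN-H adds only to the terminal C9=C10 bond of the diene (boron on C9) to give 23, zerovalent palladium then inserts into the C8–Br bond trans to C6, base-assisted transfer of C9 from boron to palladium and reductive elimination close the ring to 24, and a second oxidative addition into the remaining C8–Br bond followed by transmetalation from MeB(OH)2 and reductive elimination gives 25 with retention. The closest known reaction types are the trans-selective mono-coupling of 1,1-dibromo-1-alkenes with organoboron or organozinc reagents followed by a second coupling at the remaining C–Br bond (intermolecular), and the B-alkyl Suzuki–Miyaura macrocyclisation of an alkenyl halide onto a hydroborated terminal alkene; running both in one flask on a ring-closing substrate is the new element. The 14-membered ring closes end to end by C(sp3)–C(sp2) reductive elimination from a 15-membered palladacycle under slow-addition high dilution. No stereocentre is formed and C1 is untouched; the E geometry of C7=C8 is decided by which C–Br bond reacts first. The step needs chemoselective hydroboration (the only monosubstituted alkene, against four trisubstituted or electron-poor ones), trans-selective first oxidative addition (the C6 chain shields the cis bromide), ring closure over oligomerisation (dilution) and retention in the methylation (isolated alkenyl bromide with no allyl pathway for isomerisation).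

Step 14
Reactants: 25 methyl (1Z,4R,7Z,11E)-7,11-dimethyl-4-[(2E)-6-methylhepta-2,5-dien-2-yl]cyclotetradeca-1,7,11-triene-1-carboxylate
Product: 26 [(1Z,4R,7Z,11E)-7,11-dimethyl-4-[(2E)-6-methylhepta-2,5-dien-2-yl]cyclotetradeca-1,7,11-trien-1-yl]methanol (target)
Conditions: i-Bu2AlH (2.5 equiv), CH2Cl2, −78 °C to 0 °C; aq. potassium sodium tartrate KNaC4H4O6
Reagents that add atoms: none
Why: 1,2-Reduction of the α,β-unsaturated ester with i-Bu2AlH gives the allylic alcohol without changing the geometry of C3=C4, the other alkenes or C1.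

**Compound list**

1 | 5-bromo-2-methylpent-2-ene | CC(C)=CCCBr | starting material
2 | 5-methyl-2,3-dihydrofuran | CC1=CCCO1 | starting material
3 | (4-methylpent-3-en-1-yl)magnesium bromide | CC(C)=CCC[Mg]Br | intermediate
4 | (3Z)-4,8-dimethylnona-3,7-dien-1-ol (homonerol) | CC(C)=CCC/C(C)=C\CCO | intermediate
5 | (6Z)-9-chloro-2,6-dimethylnona-2,6-diene | CC(C)=CCC/C(C)=C\CCCl | intermediate
6 | (2E,6Z)-9-chloro-2,6-dimethylnona-2,6-dien-1-ol | OC/C(C)=C/CC/C(C)=C\CCCl | intermediate
7 | (2E,6Z)-9-chloro-2,6-dimethylnona-2,6-dienal | O=C/C(C)=C/CC/C(C)=C\CCCl | intermediate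
8 | (4R,5E,9Z)-12-chloro-5,9-dimethyldodeca-1,5,9-trien-4-ol | C=CC[C@@H](O)/C(C)=C/CC/C(C)=C\CCCl | intermediate
9 | (5R,6E,10Z)-13-chloro-2,6,10-trimethyltrideca-2,6,10-trien-5-ol | CC(C)=CC[C@@H](O)/C(C)=C/CC/C(C)=C\CCCl | intermediate
10 | (5R,6E,10Z)-13-iodo-2,6,10-trimethyltrideca-2,6,10-trien-5-ol | CC(C)=CC[C@@H](O)/C(C)=C/CC/C(C)=C\CCI | intermediate
11 | (5R,6E,10Z)-2,6,10-trimethyltrideca-2,6,10,12-tetraen-5-ol | CC(C)=CC[C@@H](O)/C(C)=C/CC/C(C)=C\C=C | intermediate
12 | (5R,6E,10Z)-5-[(1-ethoxyethenyl)oxy]-2,6,10-trimethyltrideca-2,6,10,12-tetraene | CC(C)=CC[C@@H](OC(=C)OCC)/C(C)=C/CC/C(C)=C\C=C | intermediate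
13 | ethyl (3R,4E)-4,8-dimethyl-3-[(3Z)-3-methylhexa-3,5-dien-1-yl]nona-4,7-dienoate | CC(C)=CC/C=C(\C)[C@@H](CC(=O)OCC)CC/C(C)=C\C=C | intermediate
14 | (3R,4E)-4,8-dimethyl-3-[(3Z)-3-methylhexa-3,5-dien-1-yl]nona-4,7-dienal | CC(C)=CC/C=C(\C)[C@@H](CC=O)CC/C(C)=C\C=C | intermediate
15 | methyl 2-[bis(2,2,2-trifluoroethoxy)phosphoryl]acetate | COC(=O)CP(=O)(OCC(F)(F)F)OCC(F)(F)F | starting material
16 | 2-(2-bromoethyl)-1,3-dioxolane | BrCCC1OCCO1 | starting material
17 | sodium salt of 15 (phosphonate carbanion) | [Na+].COC(=O)[CH-]P(=O)(OCC(F)(F)F)OCC(F)(F)F | intermediate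
18 | methyl 2-[bis(2,2,2-trifluoroethoxy)phosphoryl]-4-(1,3-dioxolan-2-yl)butanoate | COC(=O)C(CCC1OCCO1)P(=O)(OCC(F)(F)F)OCC(F)(F)F | intermediate
19 | methyl 2-[bis(2,2,2-trifluoroethoxy)phosphoryl]-5-oxopentanoate | COC(=O)C(CCC=O)P(=O)(OCC(F)(F)F)OCC(F)(F)F | intermediate
20 | methyl 2-[bis(2,2,2-trifluoroethoxy)phosphoryl]-6,6-dibromohex-5-enoate | COC(=O)C(CCC=C(Br)Br)P(=O)(OCC(F)(F)F)OCC(F)(F)F | intermediate
21 | potassium salt of 20 (phosphonate carbanion) | [K+].COC(=O)[C-](CCC=C(Br)Br)P(=O)(OCC(F)(F)F)OCC(F)(F)F | intermediate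
22 | methyl (2Z,5R,6E)-2-(4,4-dibromobut-3-en-1-yl)-6,10-dimethyl-5-[(3Z)-3-methylhexa-3,5-dien-1-yl]undeca-2,6,9-trienoate | CC(C)=CC/C=C(\C)[C@@H](C/C=C(\C(=O)OC)CCC=C(Br)Br)CC/C(C)=C\C=C | intermediate
23 | methyl (2Z,5R,6E)-5-[(3Z)-6-(9-borabicyclo[3.3.1]nonan-9-yl)-3-methylhex-3-en-1-yl]-2-(4,4-dibromobut-3-en-1-yl)-6,10-dimethylundeca-2,6,9-trienoate | CC(C)=CC/C=C(\C)[C@@H](C/C=C(\C(=O)OC)CCC=C(Br)Br)CC/C(C)=C\CCB1C2CCCC1CCC2 | intermediate
24 | methyl (1Z,4R,7Z,11Z)-11-bromo-7-methyl-4-[(2E)-6-methylhepta-2,5-dien-2-yl]cyclotetradeca-1,7,11-triene-1-carboxylate | CC(C)=CC/C=C(\C)[C@H]1C/C=C(\C(=O)OC)CC/C=C(\Br)CC/C=C(/C)CC1 | intermediate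
25 | methyl (1Z,4R,7Z,11E)-7,11-dimethyl-4-[(2E)-6-methylhepta-2,5-dien-2-yl]cyclotetradeca-1,7,11-triene-1-carboxylate | CC(C)=CC/C=C(\C)[C@H]1C/C=C(\C(=O)OC)CC/C=C(\C)CC/C=C(/C)CC1 | intermediate
26 | [(1Z,4R,7Z,11E)-7,11-dimethyl-4-[(2E)-6-methylhepta-2,5-dien-2-yl]cyclotetradeca-1,7,11-trien-1-yl]methanol | CC(C)=CC/C=C(\C)[C@H]1C/C=C(\CO)CC/C=C(\C)CC/C=C(/C)CC1 | target

**Step count and risks**

Total step count: 14. Longest linear sequence: 11 steps (1–8, 12, 13, 14); steps 9–11 build the phosphonate branch.

Steps most likely to fail: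

Step 13 (Proposed new method). The first oxidative addition may not distinguish the two C–Br bonds well enough. Because ring-closing transmetalation is slow at high dilution, the α-bromoalkenyl palladium intermediate may also decay by dehydrobromination, protodehalogenation or intermolecular coupling. The methylation of the hindered ring bromide may stall. The fallback fixes the alkene geometry before ring closure and asks only the known macrocyclic B-alkyl Suzuki–Miyaura coupling of the ring-closing event. It sets out from 14 (and from 15 through its sodium salt 17) and comes back at 25. Commercial pent-3-yn-1-ol is hydrozirconated and iodinated (Cp2Zr(H)Cl, THF, then I2) to give (3E)-4-iodopent-3-en-1-ol F1. I2, PPh3 and imidazole should convert it into (2E)-2,5-diiodopent-2-ene F2. Alkylation of 17 with F2 in DMF should give methyl (5E)-2-[bis(2,2,2-trifluoroethoxy)phosphoryl]-6-iodohept-5-enoate F3. Its potassium salt F4 (KN(SiMe3)2, 18-crown-6, THF, −78 °C) should condense with 14 to give methyl (2Z,5R,6E)-2-[(3E)-4-iodopent-3-en-1-yl]-6,10-dimethyl-5-[(3Z)-3-methylhexa-3,5-dien-1-yl]undeca-2,6,9-trienoate F5. 9-BBN-H then gives the C9 alkylborane F6, which is added slowly to Pd(dppf)Cl2, AsPh3 and Cs2CO3 in DMF/THF/H2O. Coupling with retention at the E iodoalkene should close the ring to 25.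

Step 3. Allylic oxidation at the internal Z alkene C11=C12, which has no deactivating allylic heteroatom, may compete with oxidation of the terminal alkene, and over-oxidation to the enal may lower the yield. The fallback builds the oxygenated E terminus by olefination instead of C–H oxidation. It sets out from 2 and comes back at 6 through enal 7, which is isolated here. Commercial 2-(2-bromoethyl)-1,3-dioxane is converted into [2-(1,3-dioxan-2-yl)ethyl]magnesium bromide F7 and coupled with 2 (NiCl2(dppp), PhMe, 80 °C) to give (3Z)-6-(1,3-dioxan-2-yl)-4-methylhex-3-en-1-ol F8. PPh3 and CCl4 should give 2-[(3Z)-6-chloro-3-methylhex-3-en-1-yl]-1,3-dioxane F9. Aqueous HCl in THF should free (4Z)-7-chloro-4-methylhept-4-enal F10. Wittig reaction with commercial 2-(triphenylphosphoranylidene)propanal (PhMe, 90 °C) should give the E enal 7, and NaBH4 with CeCl3·7H2O in MeOH should reduce it to 6.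

Step 1. β-Hydride elimination from the alkylnickel intermediate may reduce the enol ether instead of coupling, and isomerisation of the alkenylnickel species may erode the Z geometry. The fallback sets the Z alkene by syn-carbometalation of an alkyne. It sets out from 1 (through Grignard reagent 3) and comes back at 4. Reagent 3 is converted with CuBr·SMe2 (Et2O/Me2S, −45 °C) into the alkylcopper reagent, which adds syn across propyne (Normant carbocupration, alkyl group to the internal carbon) to give [(1Z)-2,6-dimethylhepta-1,5-dien-1-yl]copper F11. This should open oxirane at −30 °C to rt with retention and give 4.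

**Further compounds**

F1 | step 13 | (3E)-4-iodopent-3-en-1-ol | OCC/C=C(\C)I
F2 | step 13 | (2E)-2,5-diiodopent-2-ene | ICC/C=C(\C)I
F3 | step 13 | methyl (5E)-2-[bis(2,2,2-trifluoroethoxy)phosphoryl]-6-iodohept-5-enoate | COC(=O)C(CC/C=C(\C)I)P(=O)(OCC(F)(F)F)OCC(F)(F)F
F4 | step 13 | potassium salt of F3 (phosphonate carbanion) | [K+].COC(=O)[C-](CC/C=C(\C)I)P(=O)(OCC(F)(F)F)OCC(F)(F)F
F5 | step 13 | methyl (2Z,5R,6E)-2-[(3E)-4-iodopent-3-en-1-yl]-6,10-dimethyl-5-[(3Z)-3-methylhexa-3,5-dien-1-yl]undeca-2,6,9-trienoate | CC(C)=CC/C=C(\C)[C@@H](C/C=C(\C(=O)OC)CC/C=C(\C)I)CC/C(C)=C\C=C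
F6 | step 13 | methyl (2Z,5R,6E)-5-[(3Z)-6-(9-borabicyclo[3.3.1]nonan-9-yl)-3-methylhex-3-en-1-yl]-2-[(3E)-4-iodopent-3-en-1-yl]-6,10-dimethylundeca-2,6,9-trienoate | CC(C)=CC/C=C(\C)[C@@H](C/C=C(\C(=O)OC)CC/C=C(\C)I)CC/C(C)=C\CCB1C2CCCC1CCC2
F7 | step 3 | [2-(1,3-dioxan-2-yl)ethyl]magnesium bromide | Br[Mg]CCC1OCCCO1
F8 | step 3 | (3Z)-6-(1,3-dioxan-2-yl)-4-methylhex-3-en-1-ol | OCC/C=C(/C)CCC1OCCCO1
F9 | step 3 | 2-[(3Z)-6-chloro-3-methylhex-3-en-1-yl]-1,3-dioxane | ClCC/C=C(/C)CCC1OCCCO1
F10 | step 3 | (4Z)-7-chloro-4-methylhept-4-enal | ClCC/C=C(/C)CCC=O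
F11 | step 1 | [(1Z)-2,6-dimethylhepta-1,5-dien-1-yl]copper | CC(C)=CCC/C(C)=C\[Cu]
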